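The runs stem from a simulated flask from invented constants, and the scatter is random.

The constants are what we lack, so we make the one we need from the runs.

| flask | substrate | partner | temperature | remark | time |
|---|---|---|---|---|---|
| Sunday's | 0.048 M | 1.1 equiv | 45 °C | run made earlier |  |
| Thursday's | 0.048 M | 0.55 equiv | 60 °C | run made earlier |  |
| Tuesday's | 0.048 M | 0.83 equiv | 45 °C | run made earlier |  |
| Wednesday's | 0.072 M | 1.1 equiv | 60 °C | run made earlier |  |
| teal | 0.048 M | 1.10 equiv | 60 °C | everything together at the start | 6.0 h |
| green | 0.048 M | 1.10 equiv (fed, over 4.0 h) | 60 °C | all else is in the flask from the start; the feed brings no volume worth counting | 6.0 h |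
| amber | 0.048 M | 1.10 equiv (fed, over 4.0 h) |  | the addition at 30 °C, then warmed to 60 °C; the feed brings no volume worth counting | 6.0 h |
| red | 0.048 M | 1.10 equiv |  | everything together at the start at 30 °C, warmed to 60 °C at 4.0 h | 6.0 h |

| run | time / h | side product / % | target / % | substrate / % |
|---|---|---|---|---|
| Sunday's | 0.667 | 0.8 | 9.3 | 89.0 |
| Sunday's | 2.00 | 7.8 | 21.2 | 72.3 |
| Sunday's | 3.00 | 11.8 | 23.9 | 63.8 |
| Sunday's | 5.00 | 22.2 | 27.2 | 50.1 |
| Sunday's | 8.00 | 34.5 | 27.0 | 38.2 |
| Thursday's | 1.33 | 8.6 | 12.8 | 79.4 |
| Thursday's | 2.50 | 19.3 | 14.3 | 67.1 |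
| Thursday's | 4.00 | 30.3 | 14.0 | 57.0 |
| Thursday's | 5.00 | 37.4 | 12.6 | 49.9 |
| Thursday's | 6.00 | 42.8 | 11.6 | 45.3 |
| Tuesday's | 3.00 | 10.5 | 19.3 | 70.2 |
| Tuesday's | 5.00 | 19.6 | 21.8 | 58.5 |
| Tuesday's | 8.00 | 31.3 | 23.2 | 45.4 |
| Tuesday's | 10.0 | 39.0 | 21.4 | 39.8 |
| Tuesday's | 12.0 | 43.3 | 21.0 | 35.0 |
| Wednesday's | 0.500 | 7.9 | 22.3 | 70.4 |
| Wednesday's | 0.833 | 14.2 | 26.7 | 58.7 |
| Wednesday's | 1.50 | 28.6 | 30.3 | 43.3 |
| Wednesday's | 3.00 | 47.8 | 27.1 | 25.5 |
| Wednesday's | 6.00 | 66.1 | 22.4 | 12.7 |

(scatter of a reading: 0.5 percentage points)

- percentages count the substrate that a species holds: one side product counts as two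

1. the flask that comes out highest in amount of side product, in percent of the substrate charged; "all alike" if 1.5 percentage points covers them all (teal / green / amber / red / all alike)
2. amount of side product at the end, in percent of the substrate charged, teal
3. amount of side product at the end, in percent of the substrate charged, green
4. amount of side product at the end, in percent of the substrate charged, amber
5. amount of side product at the end, in percent of the substrate charged, red

Sunday's run looks contradictory: target reads 27.2 % at 5.00 h and 27.0 % at 8.00 h, yet substrate falls from 50.1 % to 38.2 % between them. Side product clears this up. It gains 12 percentage points while substrate loses 12 points, so between those readings of Sunday's run target acts as a passage, and we take side product to grow with c(substrate) times c(target), both as shares of the charge.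

Thursday's run has teal's substrate charge and temperature. From 2.50 h to 6.00 h its side-product clock, the gain of side product per hour divided by that product, comes to 0.923 /h.

If target stands at a share p, side product climbs pseudo-first-order, at clock times p, towards the charge less p. Thursday's first readings run back to zero side product at 0.390 h, and we borrow that delay as an estimate for teal, which gives teal 5.61 h of running. Our first round, with Sunday's 27.0 %, read at 45 °C, as p, gives 55.0 %. On that reckoning teal holds 18.0 % of substrate, and Wednesday's run, at 60 °C with 0.072 M charged, reads target at 22.4 % with substrate at 12.7 %. So we go round again with the mean of those two targets, 24.7 %, and get 54.3 %.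

In green, partner arrives over 4.0 h, so we expect target to climb during the feed and count that time as half, which gives 45.0 %. For amber and red we count the 2.00 h hot as an estimate that does not part the two, which gives both 27.6 %. Our reckoning puts teal highest.

The forecast named teal as highest, with 54.5 % for teal, 44.5 % for green, 27 % for amber and 30 % for red: “Teal is highest: it spends the longest time hot with target present.”

The flasks give 53.6 % for teal, 42.4 % for green, 26.6 % for amber and 30.4 % for red, so teal stands highest. Teal ends with 25.7 % of substrate, amber with 49.4 %.

    substrate + partner → target, rate k1*[substrate]^2*[partner] (k = 0.0400 /M²/s, Ea = 41.0 kJ/mol)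
    substrate + target → side product (k = 0.00270 /M/s, Ea = 58.0 kJ/mol)
    (constants at 60 °C)

Now the clock on green after its feed: from 4.00 h to 6.00 h substrate goes from 55.8 % to 37.0 % and target from 19.0 % to 20.5 %. The clock 0.923 /h on those means gives 17 points, and green gained 17 points.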